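No flask can hold more X than the J charged, and the meeting began from that. The substrate J passes through the intermediate G to the product X or to the other product L, J also gives the other product Q directly, and D is crystals of X. The secretary therefore wrote the balance for J, the limiting reagent: J charged equals J + G + X + L + Q, with D counted inside X.

| flask | J | remark | time |
|---|---|---|---|
| beta | 2.8 M | run made earlier |  |
| flask | 2.0 M |  | 3.0 d |

- beta (time / d: X / %): 0.167: 29.1; 0.333: 42.2; 0.833: 49.6; 1.67: 47.3; 4.00: 35.4

(scatter of a reading: 1 percentage point)

1. the moment within 3.0 d at which there is most X
2. the amount of X, in percent of the J charged, at that time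
3. earliest time at which at least nineteen twentieths of that best amount are there, in d
4. latest time at which they still are, in d

- for X the D are counted in
- as a solid, counted per litre of solution: D
- the analysis behind the earlier runs scatters by 1 percentage point, standard deviation
- steps thought possible: J -> G; G <-> X; G <-> L; J -> Q; D <-> X

It was noted that the beta run, as read, stands highest at 49.6 % at 0.833 d, and that by the balance any later fall in X must reappear in another term of the balance. The secretary then argued, as a reckoning of her own, that percentages need not carry over between charges. If D holds dissolved X steady, X is lost at a flat molar rate, a zero-order loss, whatever the charge. From the last two beta readings, each with a scatter of 1 percentage point, she got 0.143 M d⁻¹ of X lost, which she called the drain. With 2.0 M charged, she said, the drop to the asked fraction of a best near the beta peak takes 0.347 d, so she put the closing time near 1.18 d.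

The forecaster gave 50 % of X at 0.85 d, with the window open from 0.48 d to 1.6 d, and said: “One run cannot settle this, so I keep the estimates near the fit and the ranges wide”. The minutes record that this closing time is later than the secretary's.

The flask gives 48.6 % of X at 0.686 d, and the asked fraction of that stands from 0.422 d to 1.24 d.

    J → G (k = 0.372 h⁻¹)
    G ⇌ X (K = 1.51, k = 0.280 h⁻¹)
    G ⇌ L (K = 79.0, k = 0.0955 h⁻¹)
    J → Q (k = 3.67 × 10⁻⁵ h⁻¹)
    D ⇌ X, rate k5*(cs5 - [X]) while solid is left; crystals form when [X] > cs5 (solubility = 0.190 M, k = 0.140 h⁻¹)

The flask closes earlier than the forecast said and 0.0600 d later than the secretary's time. Between 1.50 d and 3.00 d this flask falls from 44.5 % to 34.0 % of X, which is 0.140 M d⁻¹, beside the drain of 0.143 M d⁻¹ read from beta, while D goes from 36.1 % to 26.6 %. The neighbouring flask, charged with 0.50 M of J, reaches a best of 40.6 %, and the drain reckons that amount gone in 1.42 d. At 3.00 d that neighbouring flask still holds 6.87 % of X, with 0 % of D.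

(The numbers in the tables are calculated for substances that don't exist; scatter was added.)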